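**Assumption:** the SMILES is read as the (R)-carbinol (C1, on ring B) with an (E)-C8=C9 olefin. Chain carbons are numbered C1 (carbinol) to C14 (benzylic to ring A). Ring A is the 1,3,5-trisubstituted phenol ring; ring B is the 3,5-dihydroxy-4-aryloxyphenyl ring. Nothing here has been run; the route is a proposal.

## Retrosynthetic overview

1. Target ⇐ global desilylation of the tris-TBS macrocycle.
2. The 22-membered ring and the C1 (R)-stereocentre ⇐ one new step: enantioselective Ni-catalysed reductive macrocyclisation of the ring-B aryl bromide onto a tethered aliphatic aldehyde (Ar–C1 bond).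
3. Seco-aldehyde ⇐ Cu-catalysed sp3–sp3 coupling (C13–C14) of a ring-A benzylic bromide with a C1–C13 chain carrying the preformed (E)-C8=C9 olefin (alkyne alkylation, then Na/NH3).
4. Diaryl ether core ⇐ Chan–Lam coupling of 4-bromo-2,6-dimethoxyphenol with an arylboronic acid made by Ir C–H borylation of methyl 3-methoxybenzoate; Me→TBS swap done early.
5. Ring order: both benzene rings are purchased; the only ring formed is the macrocycle, in the penultimate step.

## Route

**Step 1**
Reactants: 1, methyl 3-methoxybenzoate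
Product: 2, [3-methoxy-5-(methoxycarbonyl)phenyl]boronic acid
Conditions: [Ir(OMe)(cod)]2 (1 mol %), dtbpy (2 mol %), B2pin2, THF, 80 °C; then NaIO4, 1 M aq. HCl, THF/H2O, rt
Reagents that add atoms: bis(pinacolato)diboron, CC1(C)OB(OC1(C)C)B1OC(C)(C)C(C)(C)O1; water, O
Why: Sterically controlled Ir-catalysed C–H borylation of a 1,3-disubstituted arene goes to the mutually meta C5 position, and oxidative pinacol cleavage gives the boronic acid.

**Step 2**
Reactants: 2 (2 equiv), [3-methoxy-5-(methoxycarbonyl)phenyl]boronic acid; 3, 4-bromo-2,6-dimethoxyphenol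
Product: 4, methyl 3-(4-bromo-2,6-dimethoxyphenoxy)-5-methoxybenzoate
Conditions: Cu(OAc)2 (1 equiv), pyridine (5 equiv), 4 Å MS, CH2Cl2, dry air, rt, 48 h
Reagents that add atoms: none
Why: Chan–Lam–Evans oxidative C–O coupling tolerates di-ortho-substituted phenols and leaves the aryl bromide untouched, which an Ullmann coupling would not.

**Step 3**
Reactants: 4, methyl 3-(4-bromo-2,6-dimethoxyphenoxy)-5-methoxybenzoate
Product: 5, methyl 3-(4-bromo-2,6-dihydroxyphenoxy)-5-hydroxybenzoate
Conditions: BBr3 (6 equiv), CH2Cl2, −78 °C → rt; then MeOH, 50 °C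
Reagents that add atoms: none (methanol, CO, only restores the methyl ester if any is cleaved)
Why: Lewis-acid demethylation of the three aryl methyl ethers is done here because only an ester, an aryl bromide and a diaryl ether are present, all BBr3-stable.

**Step 4**
Reactants: 5, methyl 3-(4-bromo-2,6-dihydroxyphenoxy)-5-hydroxybenzoate
Product: 6, methyl 3-[4-bromo-2,6-bis(tert-butyldimethylsilyloxy)phenoxy]-5-(tert-butyldimethylsilyloxy)benzoate
Conditions: TBSCl (4 equiv), imidazole (8 equiv), DMF, rt → 40 °C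
Reagents that add atoms: TBSCl, CC(C)(C)[Si](C)(C)Cl
Why: Standard phenol silylation installs fluoride-labile groups so the final deprotection needs no acid, which protects the benzylic alcohol.

**Step 5**
Reactants: 6, the tris-TBS methyl ester
Product: 7, {3-[4-bromo-2,6-bis(TBS-oxy)phenoxy]-5-(TBS-oxy)phenyl}methanol
Conditions: DIBAL-H (2.5 equiv), CH2Cl2, −78 → −20 °C; Rochelle salt
Reagents that add atoms: none
Why: DIBAL reduces the ester to the benzylic alcohol without touching the aryl bromide or aryl silyl ethers at low temperature.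

**Step 6**
Reactants: 7, the benzylic alcohol
Product: 8, 5-bromo-2-[3-(bromomethyl)-5-(TBS-oxy)phenoxy]-1,3-bis(TBS-oxy)benzene
Conditions: CBr4, PPh3, CH2Cl2, 0 °C
Reagents that add atoms: carbon tetrabromide, BrC(Br)(Br)Br
Why: The Appel reaction converts the primary benzylic alcohol to the bromide under neutral conditions that aryl TBS ethers tolerate.

**Step 7**
Reactants: 9, 7-bromoheptan-1-ol
Product: 10, 2-[(7-bromoheptyl)oxy]tetrahydro-2H-pyran (racemic acetal)
Conditions: 3,4-dihydro-2H-pyran, PPTS (cat.), CH2Cl2, rt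
Reagents that add atoms: 3,4-dihydro-2H-pyran, C1=COCCC1
Why: Acid-catalysed THP acetalisation masks the future C1 oxygen with a group stable to acetylide, Na/NH3 and organometallic steps.

**Step 8**
Reactants: 11 (1.3 equiv), hex-5-yn-1-ol; 10, 2-[(7-bromoheptyl)oxy]tetrahydro-2H-pyran
Product: 12, 13-(tetrahydro-2H-pyran-2-yloxy)tridec-5-yn-1-ol
Conditions: n-BuLi (2.1 equiv per 11), THF/DMPU, −78 → −20 °C; then 10, → rt
Reagents that add atoms: none
Why: The alkoxide/acetylide dianion alkylates at carbon with the primary bromide (SN2), giving the C1–C13 chain with its two ends differentiated (free OH at C13, OTHP at C1).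

**Step 9**
Reactants: 12, 13-(THP-oxy)tridec-5-yn-1-ol
Product: 13, (5E)-13-(tetrahydro-2H-pyran-2-yloxy)tridec-5-en-1-ol
Conditions: Na, liq. NH3/THF, −33 °C; NH4Cl quench
Reagents that add atoms: none
Why: Dissolving-metal reduction of the internal alkyne proceeds through the trans vinyl radical/anion and sets the (E)-C8=C9 geometry with essentially complete selectivity.

**Step 10**
Reactants: 13, (5E)-13-(THP-oxy)tridec-5-en-1-ol
Product: 14, 2-{[(8E)-13-iodotridec-8-en-1-yl]oxy}tetrahydro-2H-pyran
Conditions: MsCl, Et3N, CH2Cl2, 0 °C; then NaI, acetone, 50 °C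
Reagents that add atoms: sodium iodide, [Na+].[I-]
Why: Mesylation then Finkelstein displacement gives the primary iodide under non-acidic conditions that keep the THP acetal and olefin intact.

**Step 11**
Reactants: 14 (1.5 equiv), the (8E)-iodo THP ether; 8, the benzylic bromide
Product: 15, 5-bromo-1,3-bis(TBS-oxy)-2-{3-(TBS-oxy)-5-[(6E)-14-(tetrahydro-2H-pyran-2-yloxy)tetradec-6-en-1-yl]phenoxy}benzene
Conditions: 14, t-BuLi (2.1 equiv), Et2O/pentane, −78 °C; MgBr2·OEt2, −78 → −20 °C; then 8, Li2CuCl4 (5 mol %), THF, −40 → 0 °C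
Reagents that add atoms: none
Why: Low-temperature Li–I exchange avoids the 5-exo radical cyclisation that direct Mg insertion risks, and Cu-catalysed (Kochi-type) Grignard coupling with the benzylic bromide forms C13–C14 without touching the aryl bromide or olefin.

**Step 12**
Reactants: 15, the THP ether
Product: 16, (8E)-14-{3-[4-bromo-2,6-bis(TBS-oxy)phenoxy]-5-(TBS-oxy)phenyl}tetradec-8-en-1-ol
Conditions: PPTS, EtOH, 50 °C
Reagents that add atoms: none
Why: Mild acid-catalysed transacetalisation removes the THP group while the more acid-stable aryl TBS ethers remain.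

**Step 13**
Reactants: 16, the primary alcohol
Product: 17, (8E)-14-{3-[4-bromo-2,6-bis(TBS-oxy)phenoxy]-5-(TBS-oxy)phenyl}tetradec-8-enal
Conditions: Dess–Martin periodinane, NaHCO3, CH2Cl2, rt
Reagents that add atoms: none
Why: Buffered Dess–Martin oxidation gives the aldehyde without over-oxidation, olefin migration or silyl loss.

**Step 14**
Reactants: 17, the bromo-aldehyde seco precursor
Product: 18, the tris-TBS macrocycle: 22-membered diaryl-ether cyclophane with (1R)-hydroxyl on ring B, (8E)-olefin and three phenolic TBS ethers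
Conditions: NiBr2·DME (20 mol %), (S,S)-iPr-BiOX (24 mol %; antipode confirmed beforehand on a nonanal model), Zn dust (4 equiv), THF/DMA 4:1, 45 °C, syringe-pump addition of 17 over 16 h (final 2 mM); aq. NH4Cl
Reagents that add atoms: none
Why: Proposed new method: enantioselective Ni-catalysed reductive macrocyclisation, in which L*Ni(0) adds oxidatively to the unhindered Ar–Br, the aryl-nickel species binds the ZnBr2-activated tethered aldehyde and undergoes enantio-determining 1,2-insertion on the aldehyde Si face (giving R), the Ni alkoxide transmetalates to Zn and Zn regenerates Ni(0), with slow addition favouring closure of the strain-free 22-membered ring over oligomers; the closest known reaction types are intermolecular Ni/Zn reductive (including asymmetric) arylation of aldehydes with aryl halides and Nozaki–Hiyama–Kishi macrocyclisation, neither shown as a catalytic enantioselective aryl–aldehyde macrocyclisation.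

**Step 15**
Reactants: 18, the tris-TBS macrocycle
Product: 19, the target
Conditions: TBAF (3.5 equiv), AcOH (3.5 equiv), THF, 0 °C → rt, under Ar; pH 7 buffer work-up
Reagents that add atoms: none
Why: Buffered fluoride desilylation frees the three phenols under non-acidic, non-reducing conditions, so the (R)-benzylic alcohol and (E)-olefin are not disturbed.

## Compound list

1 | methyl 3-methoxybenzoate | COC(=O)c1cccc(OC)c1 | starting material
2 | [3-methoxy-5-(methoxycarbonyl)phenyl]boronic acid | COC(=O)c1cc(OC)cc(B(O)O)c1 | intermediate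
3 | 4-bromo-2,6-dimethoxyphenol | COc1cc(Br)cc(OC)c1O | starting material
4 | methyl 3-(4-bromo-2,6-dimethoxyphenoxy)-5-methoxybenzoate | COC(=O)c1cc(OC)cc(Oc2c(OC)cc(Br)cc2OC)c1 | intermediate
5 | methyl 3-(4-bromo-2,6-dihydroxyphenoxy)-5-hydroxybenzoate | COC(=O)c1cc(O)cc(Oc2c(O)cc(Br)cc2O)c1 | intermediate
6 | methyl 3-[4-bromo-2,6-bis(TBS-oxy)phenoxy]-5-(TBS-oxy)benzoate | COC(=O)c1cc(O[Si](C)(C)C(C)(C)C)cc(Oc2c(O[Si](C)(C)C(C)(C)C)cc(Br)cc2O[Si](C)(C)C(C)(C)C)c1 | intermediate
7 | {3-[4-bromo-2,6-bis(TBS-oxy)phenoxy]-5-(TBS-oxy)phenyl}methanol | OCc1cc(O[Si](C)(C)C(C)(C)C)cc(Oc2c(O[Si](C)(C)C(C)(C)C)cc(Br)cc2O[Si](C)(C)C(C)(C)C)c1 | intermediate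
8 | 5-bromo-2-[3-(bromomethyl)-5-(TBS-oxy)phenoxy]-1,3-bis(TBS-oxy)benzene | BrCc1cc(O[Si](C)(C)C(C)(C)C)cc(Oc2c(O[Si](C)(C)C(C)(C)C)cc(Br)cc2O[Si](C)(C)C(C)(C)C)c1 | intermediate
9 | 7-bromoheptan-1-ol | OCCCCCCCBr | starting material
10 | 2-[(7-bromoheptyl)oxy]tetrahydro-2H-pyran (racemic) | BrCCCCCCCOC1CCCCO1 | intermediate
11 | hex-5-yn-1-ol | C#CCCCCO | starting material
12 | 13-(tetrahydro-2H-pyran-2-yloxy)tridec-5-yn-1-ol | OCCCCC#CCCCCCCCOC1CCCCO1 | intermediate
13 | (5E)-13-(tetrahydro-2H-pyran-2-yloxy)tridec-5-en-1-ol | OCCCC/C=C/CCCCCCCOC1CCCCO1 | intermediate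
14 | 2-{[(8E)-13-iodotridec-8-en-1-yl]oxy}tetrahydro-2H-pyran | ICCCC/C=C/CCCCCCCOC1CCCCO1 | intermediate
15 | 5-bromo-1,3-bis(TBS-oxy)-2-{3-(TBS-oxy)-5-[(6E)-14-(THP-oxy)tetradec-6-en-1-yl]phenoxy}benzene | CC(C)(C)[Si](C)(C)Oc1cc(CCCCC/C=C/CCCCCCCOC2CCCCO2)cc(Oc3c(O[Si](C)(C)C(C)(C)C)cc(Br)cc3O[Si](C)(C)C(C)(C)C)c1 | intermediate
16 | (8E)-14-{3-[4-bromo-2,6-bis(TBS-oxy)phenoxy]-5-(TBS-oxy)phenyl}tetradec-8-en-1-ol | CC(C)(C)[Si](C)(C)Oc1cc(CCCCC/C=C/CCCCCCCO)cc(Oc3c(O[Si](C)(C)C(C)(C)C)cc(Br)cc3O[Si](C)(C)C(C)(C)C)c1 | intermediate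
17 | (8E)-14-{3-[4-bromo-2,6-bis(TBS-oxy)phenoxy]-5-(TBS-oxy)phenyl}tetradec-8-enal | CC(C)(C)[Si](C)(C)Oc1cc(CCCCC/C=C/CCCCCCC=O)cc(Oc3c(O[Si](C)(C)C(C)(C)C)cc(Br)cc3O[Si](C)(C)C(C)(C)C)c1 | intermediate
18 | tris-TBS ether of the target: (1R,8E) 22-membered macrocycle | CC(C)(C)[Si](C)(C)Oc1cc2cc(c1)Oc1c(O[Si](C)(C)C(C)(C)C)cc(cc1O[Si](C)(C)C(C)(C)C)[C@H](O)CCCCCC/C=C/CCCCC2 | intermediate
19 | target, (1R,8E) | Oc1cc2cc(c1)Oc1c(O)cc(cc1O)[C@H](O)CCCCCC/C=C/CCCCC2 | target

## Summary

Total steps: 15. Longest linear sequence: 11 (Steps 1–6, then 11–15); the chain branch is Steps 7–10.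

Steps most likely to fail, with fallbacks:

1. **Step 14 (proposed new enantioselective Ni reductive macrocyclisation).** Risks are oligomerisation, protodebromination, aldehyde reduction and low ee. Fallback with known chemistry: carry the aryl iodide analogue (use 4-iodo-2,6-dimethoxyphenol in Step 2) and close the ring by stoichiometric Ni/Cr Nozaki–Hiyama–Kishi macrocyclisation at high dilution to the racemic carbinol. Then oxidise with Dess–Martin periodinane to the macrocyclic aryl ketone and reduce with (S)-Me-CBS/BH3·SMe2 to (R)-18.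
2. **Step 2 (Chan–Lam coupling of a 2,6-disubstituted, oxidisable phenol).** Fallback: metal-free O-arylation of 3 with the aryl(2,4,6-trimethoxyphenyl)iodonium salt made from methyl 3-iodo-5-methoxybenzoate (base, rt). This is electrophilic aryl transfer instead of oxidative Cu coupling, and it tolerates hindered phenols and aryl bromides.
3. **Step 11 (sp3–sp3 coupling with a 5-hexenyl-type organometallic; cyclisation or homocoupling).** Fallback: couple 8 with the olefin-free Grignard from 2-(4-bromobutyl)-1,3-dioxolane, hydrolyse to the 6-arylhexanal, and build C8=C9 at the union stage by Julia–Kocienski olefination with the 1-phenyltetrazol-5-yl sulfone of 8-(THP-oxy)octane (KHMDS, DME, −60 °C, E-selective). Steps 12–15 then follow unchanged.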